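The target is a meso cyclobutane made of two identical CH(CO2H)–C(CH3)(pyranonyl) halves joined head to head: C1–C2 links the carboxyl-bearing carbons, C3–C4 the two quaternary carbons. Following the presumed biosynthesis, one intramolecular [2+2] photocycloaddition forms both bonds and closes the four-membered ring, the C3–C4 bond creating the vicinal quaternary centres. The precursor is the diester of 1,8-dihydroxynaphthalene with two molecules of (E)-3-(4-methoxy-3-methyl-2-oxo-2H-pyran-6-yl)but-2-enoic acid: the cis-1,2-dicarboxyl unit of the ring is exploited as a two-point anchor that stacks the enoates parallel, and the E geometry then fixes all four stereocentres. The monomer arises from a 6-acetylpyranone by Horner–Wadsworth–Emmons olefination.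

Key step: step 7

Remark on the chemistry: the target is taken as the meso isomer (1R,2S,3R,4S; mirror plane through the midpoints of C1–C2 and C3–C4), with the two carboxyl groups cis, the two pyranone rings cis, and each pyranone trans to the carboxyl group on the neighbouring carbon, so only relative configuration has to be controlled.

Step 1
Reactants: 1 ethyl 2-methylacetoacetate; 2 methyl 2,2-dimethoxypropanoate
Product: 4 6-(1,1-dimethoxyethyl)-4-hydroxy-3-methyl-2H-pyran-2-one, via ethyl 6,6-dimethoxy-2-methyl-3,5-dioxoheptanoate 3 (not isolated)
Conditions: 1 (2 equiv), LDA (4.2 equiv), THF, −78 → 0 °C; then 2, −78 °C → rt; AcOH quench; then DBU, PhMe, 80 °C; aq. citric acid work-up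
Reagents that add atoms: none
Why: Huckin–Weiler γ-acylation, in which the dianion of the β-keto ester attacks the non-enolisable, inductively activated ketal ester through its terminal carbon to give the 3,5-dioxo ester, whose C5 enol oxygen is then lactonised onto the ethyl ester by DBU (6-exo-trig acyl substitution) to give the 4-hydroxy-2-pyranone, no stereocentre surviving.

Step 2
Reactants: 4 6-(1,1-dimethoxyethyl)-4-hydroxy-3-methyl-2H-pyran-2-one
Product: 5 6-(1,1-dimethoxyethyl)-4-methoxy-3-methyl-2H-pyran-2-one
Conditions: Me2SO4, K2CO3, acetone, reflux
Reagents that add atoms: dimethyl sulfate, COS(=O)(=O)OC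
Why: Williamson-type O-methylation of the vinylogous acid, the potassium salt reacting with dimethyl sulfate at the 4-oxygen to give the 4-methoxy-2-pyranone (the usual outcome for 3-alkyl-4-hydroxy-2-pyranones under these conditions) while the ketal is inert to base.

Step 3
Reactants: 5 6-(1,1-dimethoxyethyl)-4-methoxy-3-methyl-2H-pyran-2-one
Product: 6 6-acetyl-4-methoxy-3-methyl-2H-pyran-2-one
Conditions: TFA/H2O (9:1), 0 °C → rt
Reagents that add atoms: water, O
Why: Acid-catalysed ketal hydrolysis through the oxocarbenium ion should release the methyl ketone, while the ring methoxy group (a vinylogous ester) and the lactone are stable to aqueous TFA.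

Step 4
Reactants: 6 6-acetyl-4-methoxy-3-methyl-2H-pyran-2-one; 7 tert-butyl diethylphosphonoacetate
Product: 8 tert-butyl (E)-3-(4-methoxy-3-methyl-2-oxo-2H-pyran-6-yl)but-2-enoate
Conditions: NaH, THF, 0 °C → rt, dark
Reagents that add atoms: none
Why: Horner–Wadsworth–Emmons olefination of the electron-poor heteroaryl methyl ketone, in which the E alkene (pyranone trans to the ester) should predominate because the reversible addition funnels through the oxaphosphetane that keeps the bulky tert-butyl ester anti to the larger pyranone substituent, any Z isomer being removed by chromatography.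

Step 5
Reactants: 8 tert-butyl (E)-3-(4-methoxy-3-methyl-2-oxo-2H-pyran-6-yl)but-2-enoate
Product: 9 (E)-3-(4-methoxy-3-methyl-2-oxo-2H-pyran-6-yl)but-2-enoic acid
Conditions: TFA/CH2Cl2 (1:4), rt, dark
Reagents that add atoms: none
Why: Acidolysis of the tert-butyl ester (E1 loss of 2-methylpropene) should free the acid without base, so the pyranone lactone and the E geometry are untouched.

Step 6
Reactants: 9 (E)-3-(4-methoxy-3-methyl-2-oxo-2H-pyran-6-yl)but-2-enoic acid (2.2 equiv); 10 1,8-dihydroxynaphthalene
Product: 11 naphthalene-1,8-diyl bis[(E)-3-(4-methoxy-3-methyl-2-oxo-2H-pyran-6-yl)but-2-enoate]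
Conditions: DCC, DMAP (cat.), CH2Cl2, 0 °C → rt, dark
Reagents that add atoms: none
Why: Steglich esterification, in which the O-acylisourea and N-acylpyridinium of 9 acylate both peri hydroxyl groups under nearly neutral conditions that avoid the vinylketene deconjugation an acid chloride with amine base could cause, the alkene geometry being retained.

Step 7
Reactants: 11 naphthalene-1,8-diyl bis[(E)-3-(4-methoxy-3-methyl-2-oxo-2H-pyran-6-yl)but-2-enoate]
Product: 12 cyclic naphthalene-1,8-diyl diester of the target diacid (cyclobutane fused to a nine-membered dilactone ring; ester carbons cis, pyranones cis to each other and trans to the ester carbons; meso)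
Conditions: hν (365 nm LED), microcrystalline 11 as a thin layer between Pyrex plates or as a stirred aqueous slurry, rt
Reagents that add atoms: none
Why: Excitation of one pyranone-conjugated enoate in the crystal gives an excited alkene that adds to the second enoate, which the peri oxygens of the naphthalene hold parallel and within bonding distance, so the Cα–Cα′ bond and the Cβ–Cβ′ bond between the two fully substituted carbons form in one suprafacial–suprafacial [2π+2π] event. The closest known reaction type is the template-directed topochemical [2+2] photodimerisation of cinnamate diesters of 1,8-dihydroxynaphthalene to β-truxinates, applied here to a β-methyl, β-heteroaryl acrylate. The cyclobutane closes in the straight (head-to-head) mode and the nine-membered dilactone ring closes with it through the Cα–Cα′ bond, exo with respect to both alkenes (9-exo-trig); should the addition be stepwise, that bond forms first and the pyranone-stabilised bis-tertiary 1,4-biradical then collapses through the quaternary–quaternary bond to close the four-membered ring. All four stereocentres arise here: the E geometry of each alkene places each pyranone trans and each methyl cis to the neighbouring carboxyl carbon, and the template forces the syn head-to-head approach that sets the two carboxyl carbons cis and hence the two pyranones cis, giving the meso isomer. The step needs head-to-head regioselectivity and chemoselectivity for the exocyclic C=C bonds over the pyranone ring double bonds (ring [2+2] or 4π electrocyclisation); the tether aligns only the exocyclic alkenes, 365 nm light reaches only the long-wavelength tail of the extended enoate chromophore, and lattice confinement should suppress E/Z isomerisation.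

Step 8
Reactants: 12 cyclic naphthalene-1,8-diyl diester of the target diacid
Product: 13 (1R,2S,3R,4S)-3,4-bis(4-methoxy-3-methyl-2-oxo-2H-pyran-6-yl)-3,4-dimethylcyclobutane-1,2-dicarboxylic acid (meso)
Conditions: LiOH·H2O, THF/H2O (3:1), 0 °C; then 1 M HCl to pH 2
Reagents that add atoms: lithium hydroxide, [Li+].[OH-]
Why: Saponification of the two activated aryl esters, which hydroxide should cleave at 0 °C far faster than it attacks the vinylogous-carbonate pyranone rings, the first-formed carboxylate shielding its α-carbon from deprotonation so that the cis relationship is kept, and acidification giving the diacid and returning the template.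

Compound list
1 | ethyl 2-methylacetoacetate (ethyl 2-methyl-3-oxobutanoate) | CCOC(=O)C(C)C(C)=O | starting material
2 | methyl 2,2-dimethoxypropanoate | COC(=O)C(C)(OC)OC | starting material
3 | ethyl 6,6-dimethoxy-2-methyl-3,5-dioxoheptanoate (racemic, not isolated) | CCOC(=O)C(C)C(=O)CC(=O)C(C)(OC)OC | intermediate
4 | 6-(1,1-dimethoxyethyl)-4-hydroxy-3-methyl-2H-pyran-2-one | COC(C)(OC)c1cc(O)c(C)c(=O)o1 | intermediate
5 | 6-(1,1-dimethoxyethyl)-4-methoxy-3-methyl-2H-pyran-2-one | COC(C)(OC)c1cc(OC)c(C)c(=O)o1 | intermediate
6 | 6-acetyl-4-methoxy-3-methyl-2H-pyran-2-one | CC(=O)c1cc(OC)c(C)c(=O)o1 | intermediate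
7 | tert-butyl diethylphosphonoacetate | CCOP(=O)(OCC)CC(=O)OC(C)(C)C | starting material
8 | tert-butyl (E)-3-(4-methoxy-3-methyl-2-oxo-2H-pyran-6-yl)but-2-enoate | COc1cc(/C(C)=C/C(=O)OC(C)(C)C)oc(=O)c1C | intermediate
9 | (E)-3-(4-methoxy-3-methyl-2-oxo-2H-pyran-6-yl)but-2-enoic acid | COc1cc(/C(C)=C/C(=O)O)oc(=O)c1C | intermediate
10 | 1,8-dihydroxynaphthalene | Oc1cccc2cccc(O)c12 | starting material
11 | naphthalene-1,8-diyl bis[(E)-3-(4-methoxy-3-methyl-2-oxo-2H-pyran-6-yl)but-2-enoate] | COc1cc(/C(C)=C/C(=O)Oc2cccc3cccc(OC(=O)/C=C(\C)c4cc(OC)c(C)c(=O)o4)c23)oc(=O)c1C | intermediate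
12 | cyclic naphthalene-1,8-diyl ester of the target diacid (meso; ester carbons cis, pyranones cis to each other and trans to the ester carbons) | COc1cc([C@@]2(C)[C@@H]3C(=O)Oc4cccc5cccc(OC(=O)[C@@H]3[C@@]2(C)c2cc(OC)c(C)c(=O)o2)c45)oc(=O)c1C | intermediate
13 | (1R,2S,3R,4S)-3,4-bis(4-methoxy-3-methyl-2-oxo-2H-pyran-6-yl)-3,4-dimethylcyclobutane-1,2-dicarboxylic acid (meso) | COc1cc([C@@]2(C)[C@H](C(=O)O)[C@H](C(=O)O)[C@@]2(C)c2cc(OC)c(C)c(=O)o2)oc(=O)c1C | target

Total step count: 8
Longest linear sequence: 8 steps (1 → 13)

Steps most likely to fail

Step 7. The lattice of 11 may hold the two enoates in a geometry that does not react, or the excitation may be diverted into photochemistry of the pyranone rings or into E/Z isomerisation at crystal defects, so that the head-to-head adduct forms slowly or not at all. The fallback sets out from 9 and comes back to the route at 13; it replaces the solid-state template by a traceless five-atom tether in solution. Acid 9 would be dehydrated with DCC (0.5 equiv, CH2Cl2, 0 °C) to the symmetric anhydride bis[(E)-3-(4-methoxy-3-methyl-2-oxo-2H-pyran-6-yl)but-2-enoic] anhydride F1. Triplet sensitisation of this 1,6-diene (thioxanthen-9-one, 405 nm LED, dry CH2Cl2, rt) should follow the rule of five: the α,α′ bond closes the five-membered anhydride ring first, and the bis-tertiary 1,4-biradical then collapses through the quaternary–quaternary bond with both pyranones on the convex face. This should give the cis-fused 6,7-dimethyl-6,7-bis(4-methoxy-3-methyl-2-oxo-2H-pyran-6-yl)-3-oxabicyclo[3.2.0]heptane-2,4-dione F2, which water in THF at rt should open to 13.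

Step 8. Hydroxide may attack the pyranone lactones (ring opening or loss of the 4-methoxy group) or epimerise a carbon α to an ester carbonyl before both aryl esters are cleaved. The fallback sets out from 12 and comes back at 13, and avoids hydroxide altogether. Transesterification with K2CO3 (cat.) in MeOH at 0 °C should release the template and give the dimethyl ester dimethyl (1R,2S,3R,4S)-3,4-bis(4-methoxy-3-methyl-2-oxo-2H-pyran-6-yl)-3,4-dimethylcyclobutane-1,2-dicarboxylate F3; methoxide exchange at the pyranone C4 is degenerate and ring opening by methoxide is reversible. The two methyl esters would then be cleaved under neutral conditions with Me3SnOH (1,2-dichloroethane, 80 °C; dilute HCl work-up) to give 13.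

Step 4. Addition of the phosphonate anion may be only weakly E-selective, or may lose out to enolisation of the methyl ketone or to conjugate attack on the pyranone. The fallback sets out from 6 and comes back at 8, and builds the alkene by addition and elimination under thermodynamic control. Aldol addition of the lithium enolate of tert-butyl acetate (LDA, THF, −78 °C) should give the tertiary alcohol tert-butyl 3-hydroxy-3-(4-methoxy-3-methyl-2-oxo-2H-pyran-6-yl)butanoate F4 (racemic). Dehydration with Martin sulfurane, Ph2S[OC(CF3)2Ph]2 (CH2Cl2, rt), followed by equilibration with DBU (cat.), should move any exo-methylene or Z isomer to the conjugated E enoate 8.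

Further compounds
F1 | step 7 | bis[(E)-3-(4-methoxy-3-methyl-2-oxo-2H-pyran-6-yl)but-2-enoic] anhydride | COc1cc(/C(C)=C/C(=O)OC(=O)/C=C(\C)c2cc(OC)c(C)c(=O)o2)oc(=O)c1C
F2 | step 7 | cis-fused 6,7-dimethyl-6,7-bis(4-methoxy-3-methyl-2-oxo-2H-pyran-6-yl)-3-oxabicyclo[3.2.0]heptane-2,4-dione (both pyranones exo, meso) | COc1cc([C@@]2(C)[C@@H]3C(=O)OC(=O)[C@@H]3[C@@]2(C)c2cc(OC)c(C)c(=O)o2)oc(=O)c1C
F3 | step 8 | dimethyl (1R,2S,3R,4S)-3,4-bis(4-methoxy-3-methyl-2-oxo-2H-pyran-6-yl)-3,4-dimethylcyclobutane-1,2-dicarboxylate (meso) | COc1cc([C@@]2(C)[C@H](C(=O)OC)[C@H](C(=O)OC)[C@@]2(C)c2cc(OC)c(C)c(=O)o2)oc(=O)c1C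
F4 | step 4 | tert-butyl 3-hydroxy-3-(4-methoxy-3-methyl-2-oxo-2H-pyran-6-yl)butanoate (racemic) | COc1cc(C(C)(O)CC(=O)OC(C)(C)C)oc(=O)c1C
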